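The rate constants are hidden, so the questions start from the charges and the red run.

| setting | red | zeta | gamma |
|---|---|---|---|
| Z | 0.81 M (fed, over 80 min) | 0.81 M (fed, over 80 min) | 0.81 M (fed, over 250 min) |
| E | 3.4 mM | 2.3 mM | 2.3 mM |
| remark | run made earlier; the fed solution adds 1.0 times the starting volume | the fed solution adds 1.0 times the starting volume | the fed solution adds 1.0 times the starting volume |
| time |  | 4.0 h | 4.0 h |

- red (time / min: Q / %): 4.00: 1.1; 12.0: 0; 20.0: 2.1; 30.0: 7.6; 50.0: 17.8

(standard deviation of a reading: 1 percentage point)

- charges are per starting volume, the dose included; the dosed solution carries all of it
- the average divides the monomer in chains by the number of chains begun, living and dead together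
- the numbers in the tables scatter with a standard deviation of 1 percentage point
- percentages count the whole charge, also what has not yet gone in
- the earlier runs do not show the number of chains; that part of a forecast is a guess
- no earlier run changes the charge of E; that part of a forecast is a guess

- which of the two ends with the longer chains by the average number of monomer units in a chain (chains begun, living or dead) ("neither" if they lie within 10%) (zeta / gamma / neither)
- average number of monomer units in a chain (chains begun, living or dead) at the end, zeta
- average number of monomer units in a chain (chains begun, living or dead) at the end, gamma

What does the average length count? It counts monomer in chains over chains begun. If each E begins one chain, the chains begun equal the charge of E. The charge of Z divided by the charge of E, here 352, I call the full-charge length: the units per chain if the whole charge of Z stood in chains. The average is then this length times the fraction of the charge held as Q.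

Is one chain per E shown? No: “Chain count is a guess”, and the red run gives no count. But zeta and gamma share their charges, so they share one full-charge length, and the comparison rests on the fraction in Q.

How do you reach that fraction? I take the rate of making Q as Z at hand times a steady concentration of active ends, a pseudo-first-order picture. At 50.0 min the red run has been fed 62.5% of its Z, but the reading of Q is 17.8%, which is less. That lag gives about 0.015 per minute.

Where is this weakest? The red readings stop at 50.0 min, earlier than the end of the dose at 80 min. Steady active ends over the 4.0 h of the new flasks are therefore an assumption.

And your forecast? Zeta ends longer, at 265 (range 170 to 500), and gamma reaches 187 (range 120 to 360). These are 75.2% and 53.1% of the full-charge length.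

The flasks give 123 for zeta and 40.5 for gamma, so zeta is longer.

    Z + E → L + Q (k = 1.47 M⁻¹ min⁻¹)
    Z + L → Q + L, rate k2*[L]*[Z] (k = 33.0 M⁻¹ min⁻¹)
    Q + L → Z + L, rate k3*[L] as long as [Q] is above zero (k = 3.65 min⁻¹)
    2 Z → D (k = 3.78 × 10⁻⁵ M⁻¹ min⁻¹)
    L → J (k = 0.0265 min⁻¹)

E stands at 0% of its charge in zeta and at 0% in gamma at the end, and the full-charge length times zeta's Q of 35.0% gives 123, while times gamma's 11.5% it gives 40.5. The difference in dosing time is the main reason for the gap: gamma, dosed over 250 min, gives 40.5, and the same run with that difference taken away, so dosed over zeta's 80 min, gives 123. One more flask, like zeta but with 0.0057 M of E, ends with 0% of that E and has a full-charge length of 142, and its Q of 55.0% gives 78.1, against a simulated length of 78.1.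

(The data were generated by integration for substances that don't exist.)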